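Electrophile and target together stay at 99.8% of the charge in Monday's run and 100% in Wednesday's at the last reading, so each electrophile gone stands as one target.

all flasks: electrophile 1.2 M
- Monday's: nucleophile 0.66 M; free base 1.8 M; run made earlier
- Wednesday's: nucleophile 0.99 M; free base 1.8 M; run made earlier
- flask: nucleophile 1.32 M; free base 1.80 M; time 40 min

| run | time / min | electrophile / % | target / % |
|---|---|---|---|
| Monday's | 2.00 | 90.2 | 10.5 |
| Monday's | 4.00 | 83.0 | 17.0 |
| Monday's | 10.0 | 71.3 | 29.0 |
| Monday's | 25.0 | 61.1 | 38.7 |
| Wednesday's | 2.00 | 85.3 | 14.8 |
| Wednesday's | 4.00 | 75.9 | 23.8 |
| Wednesday's | 10.0 | 61.6 | 39.6 |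
| Wednesday's | 25.0 | 48.9 | 51.3 |

(readings scatter by 0.3 percentage points)

- the earlier runs do not show how much of nucleophile is bound; that part of a forecast is a guess
- a reading or a percentage of target counts all its forms, free or not

* part of the electrophile that has reacted at 40 min
* share of the unused nucleophile that is free and not bound as protonated nucleophile, at 40 min

But Wednesday's nucleophile, 1.50 times Monday's charge, wins 1.33 times the target by 25.0 min, so in these two runs target does not follow the nucleophile charged mole for mole. Target won per nucleophile charged by 25.0 min, the nucleophile yield, is 0.704 on Monday and 0.622 on Wednesday. The flask's charge lies one equal step further, so the same fall gives it 0.540. That is 59.4% reacted at 25.0 min by the reckoning made here, which stands below the forecast's figure for 40 min; this reckoning expects somewhat more by 40 min, but the last reading stands at 25.0 min. The runs do not show how much nucleophile is bound. The forecast, reading the slowing as “released acid tying up nucleophile, with free base buffering it”, gives at 40 min 70% (64% to 76%) of the electrophile reacted and 25% (14% to 38%) of the unused nucleophile free.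

At 40 min the flask gives 64.5% of the electrophile reacted and 95.5% of the unused nucleophile free.

    acid set free + free base ⇌ salt of the base, settled at all times (K = 46000 M⁻¹)
    crystals ⇌ target, rate k2*(cs2 - [target]) while solid is left; crystals form when [target] > cs2 (solubility = 14.0 mM, k = 2.80 min⁻¹)
    2 nucleophile → self-condensation product (k = 0.0430 M⁻¹ min⁻¹)
    nucleophile + acid set free ⇌ protonated nucleophile, settled at all times (K = 2900 M⁻¹)
    electrophile + nucleophile → acid set free + target (k = 0.0960 M⁻¹ min⁻¹)

The flask's nucleophile yield comes to 0.586 at 40 min, a lift of 0.0460 over the line's figure for 25.0 min, and at 40 min the flask holds 0.243 M of self-condensation product, two nucleophile each. Charged at 1.10 equivalents, nucleophile is the limiting reagent in this flask, with 4.4% of its own charge left at 40 min against 36% of the electrophile's. On the neighbouring flask, the same but for its 0.53 M of nucleophile, the line gives 0.736, and the same lift makes 34.5% reacted at 40 min. That neighbouring flask gives 35.3%.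

The data are simulated for an exercise.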